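**Plan**

1. Cuts, in this order: (a) the interflavan bond from C4 of the upper (5-deoxy) flavan unit to C6 of the lower afzelechin unit; (b) the aryl ether bond O1–C8a of the upper pyran ring C; (c) the bond from C2 to ring B (aryl ketone from a Weinreb amide). What remains is (S)-3-(4-hydroxyphenyl)lactic acid, which carries C3, C4 and ring A.
2. Enabling feature: in the upper unit the 7-OH of ring A is para to C4a, and C8a is ortho to C4a, so ring A is a para-alkylphenol. As its para-quinol, C8a is a β-carbon of a cross-conjugated dienone within six-ring reach of the C2 hydroxyl, and loss of the C4a hydroxyl as water returns the arene with the 7-OH in place. The result is a net C–H etherification with no halogen on ring A.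
3. Forward order: chain and ring B are joined (steps 1–4), C2 is set (5), ring A is dearomatised (6–7), ring C is closed and ring A rearomatised (8), C4 is oxidised (9–10) and joined to C6 of a C8-brominated afzelechin ether (11–13), and all benzyl groups and the bromine are removed (14).
4. Stereochemistry: C3 is bought (L-tyrosine series); C2 comes from a chelation-controlled reduction relayed from C3; C4 comes from attack on the flavan-4-yl cation anti to the C3 substituent; the lower C2 and C3 are bought with (2R,3S)-afzelechin; the C8 bromine enforces the 4→6 linkage.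

Key step: step 8

Assumption: (S)-3-(4-hydroxyphenyl)lactic acid (the hydroxy acid of the L-tyrosine series) and (2R,3S)-afzelechin are bought in enantiopure form.

**Route**

Step 1
Reactants: 1 (S)-2-hydroxy-3-(4-hydroxyphenyl)propanoic acid; 2 allyl bromide
Product: 3 allyl (S)-3-[4-(allyloxy)phenyl]-2-hydroxypropanoate
Conditions: allyl bromide (2.3 equiv), K2CO3 (2.5 equiv), DMF, 23 °C
Reagents that add atoms: allyl bromide, C=CCBr
Why: Williamson-type O-alkylation under K2CO3 should allylate only the carboxylate and the phenoxide, leaving the secondary alcohol free and the stereocenter untouched; the aryl allyl ether is the temporary cap of the ring A phenol.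

Step 2
Reactants: 3 allyl (S)-3-[4-(allyloxy)phenyl]-2-hydroxypropanoate; 4 benzyl 2,2,2-trichloroacetimidate
Product: 5 allyl (S)-3-[4-(allyloxy)phenyl]-2-(benzyloxy)propanoate
Conditions: imidate 4 (1.5 equiv), TfOH (5 mol%), CH2Cl2/cyclohexane, 0 → 23 °C
Reagents that add atoms: benzyl 2,2,2-trichloroacetimidate, N=C(OCc1ccccc1)C(Cl)(Cl)Cl
Why: Acid-catalysed O-benzylation with the trichloroacetimidate needs no base, so the α-stereocenter cannot enolise; this benzyl ether later supplies the chelating oxygen for step 5 and blocks the C3 oxygen in step 8.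

Step 3
Reactants: 5 allyl (S)-3-[4-(allyloxy)phenyl]-2-(benzyloxy)propanoate; 6 N,O-dimethylhydroxylamine hydrochloride
Product: 7 (S)-3-[4-(allyloxy)phenyl]-2-(benzyloxy)-N-methoxy-N-methylpropanamide
Conditions: MeNHOMe·HCl (1.6 equiv), i-PrMgCl (3.2 equiv), THF, −20 °C
Reagents that add atoms: N,O-dimethylhydroxylamine hydrochloride, CNOC.Cl
Why: Weinreb amide formation by aminolysis of the ester with the chloromagnesium amide of MeNHOMe should proceed at low temperature without touching the α-stereocenter.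

Step 4
Reactants: 7 (S)-3-[4-(allyloxy)phenyl]-2-(benzyloxy)-N-methoxy-N-methylpropanamide; 8 4-(benzyloxy)phenylmagnesium bromide
Product: 9 (S)-3-[4-(allyloxy)phenyl]-2-(benzyloxy)-1-[4-(benzyloxy)phenyl]propan-1-one
Conditions: ArMgBr 8 (1.5 equiv), THF, −10 → 0 °C; aqueous NH4Cl
Reagents that add atoms: 4-(benzyloxy)phenylmagnesium bromide, Br[Mg]c1ccc(OCc2ccccc2)cc1
Why: Weinreb ketone synthesis: the magnesium-chelated tetrahedral adduct survives until work-up, so exactly one aryl group (ring B) is delivered.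

Step 5
Reactants: 9 (S)-3-[4-(allyloxy)phenyl]-2-(benzyloxy)-1-[4-(benzyloxy)phenyl]propan-1-one
Product: 10 (1R,2S)-3-[4-(allyloxy)phenyl]-2-(benzyloxy)-1-[4-(benzyloxy)phenyl]propan-1-ol
Conditions: Zn(BH4)2 (1.5 equiv), Et2O, −20 → 0 °C; aqueous NH4Cl
Reagents that add atoms: none
Why: Chelation-controlled ketone reduction: zinc ties the carbonyl oxygen to the α-benzyloxy oxygen in a five-membered chelate and hydride enters from the face of the α-hydrogen, which should set the new carbinol center (the future C2) anti to the benzyloxy center, that is (1R,2S).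

Step 6
Reactants: 10 (1R,2S)-3-[4-(allyloxy)phenyl]-2-(benzyloxy)-1-[4-(benzyloxy)phenyl]propan-1-ol
Product: 11 4-[(2S,3R)-2-(benzyloxy)-3-[4-(benzyloxy)phenyl]-3-hydroxypropyl]phenol
Conditions: Pd(PPh3)4 (3 mol%), morpholine (5 equiv), THF, 23 °C
Reagents that add atoms: none
Why: Tsuji–Trost allyl transfer from the aryl allyl ether to morpholine through a π-allylpalladium complex should free only the ring A phenol; benzyl ethers and the benzylic alcohol are inert.

Step 7
Reactants: 11 4-[(2S,3R)-2-(benzyloxy)-3-[4-(benzyloxy)phenyl]-3-hydroxypropyl]phenol; 12 potassium peroxymonosulfate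
Product: 14 4-[(2S,3R)-2-(benzyloxy)-3-[4-(benzyloxy)phenyl]-3-hydroxypropyl]-4-hydroxycyclohexa-2,5-dien-1-one (para-quinol), via para-hydroperoxy dienone 13 (not isolated)
Conditions: KHSO5 (as the triple salt 2KHSO5·KHSO4·K2SO4, excess), NaHCO3, MeCN/H2O, 23 °C; then Me2S (3 equiv)
Reagents that add atoms: potassium peroxymonosulfate (source of singlet oxygen), [K+].[O-]S(=O)(=O)OO
Why: Oxidative dearomatisation of a para-alkylphenol: singlet oxygen from base-induced self-decomposition of KHSO5 adds to the phenolate at the para carbon (the future C4a) to give the hydroperoxy dienone, which Me2S reduces to the para-quinol; because oxygen is delivered to C4a directly and not through a phenoxonium ion, the free C2 hydroxyl cannot form a spiro ether there, and the benzyl-protected ring B is not attacked.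

Step 8
Reactants: 14 4-[(2S,3R)-2-(benzyloxy)-3-[4-(benzyloxy)phenyl]-3-hydroxypropyl]-4-hydroxycyclohexa-2,5-dien-1-one
Product: 16 (2R,3S)-3-(benzyloxy)-2-[4-(benzyloxy)phenyl]chroman-7-ol, via bicyclic oxa-Michael adduct 15 (not isolated)
Conditions: TsOH·H2O (0.2 equiv), CH2Cl2, 23 → 40 °C
Reagents that add atoms: none
Why: TsOH activates the cross-conjugated dienone of 14 and the C2 hydroxyl adds to a β-carbon (the future C8a) in an intramolecular oxa-Michael addition; the closest known reaction type is the acid-catalysed cyclisation of hydroxyalkyl para-quinols joined to the dehydrative rearomatisation of 4-hydroxycyclohex-2-enones (dearomatisation, conjugate addition, rearomatisation). The pyran ring closes in the 6-exo-trig mode, and although the two β-carbons are diastereotopic, both adducts converge on the same product. The cis-fused adduct 15 enolises toward C8 and loses the tertiary, now doubly allylic C4a hydroxyl as water through a hydroxy-arenium ion, which sheds the C8a proton, so ring A is aromatic again and the dienone oxygen returns as the 7-OH. No lasting stereocenter is created: C4a and C8a of 15 (cis by the geometry of the tether) become sp2, while C2 and C3 keep their configuration because no bond to them is broken. The selectivity needed is six-ring closure through the C2 oxygen in place of five-ring closure through the C3 oxygen, which the C3 benzyl ether secures, and ring B stays out because it was never dearomatised.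

Step 9
Reactants: 16 (2R,3S)-3-(benzyloxy)-2-[4-(benzyloxy)phenyl]chroman-7-ol; 17 benzyl bromide
Product: 18 (2R,3S)-3,7-bis(benzyloxy)-2-[4-(benzyloxy)phenyl]chromane
Conditions: BnBr (1.2 equiv), K2CO3 (2 equiv), DMF, 23 °C
Reagents that add atoms: benzyl bromide, BrCc1ccccc1
Why: Williamson etherification of the phenol; capping the 7-OH takes the nucleophilic free-phenol ring out of the Friedel–Crafts step and leaves only benzyl ethers for the final hydrogenolysis.

Step 10
Reactants: 18 (2R,3S)-3,7-bis(benzyloxy)-2-[4-(benzyloxy)phenyl]chromane; 19 2-ethoxyethanol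
Product: 20 (2R,3S)-3,7-bis(benzyloxy)-2-[4-(benzyloxy)phenyl]-4-(2-ethoxyethoxy)chromane (C4 epimers, either serves)
Conditions: DDQ (1.5 equiv), 2-ethoxyethanol (5 equiv), CH2Cl2, 23 °C
Reagents that add atoms: 2-ethoxyethanol, CCOCCO
Why: DDQ-mediated oxidative benzylic etherification: hydride should leave from C4–H, which is activated by both the para 7-benzyloxy group and the ortho ring oxygen O1 (a 2,4-dialkoxybenzyl position), in preference to C2–H, and the alcohol traps the cation; the configuration at C4 is irrelevant because the center is ionised again in step 13.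

Step 11
Reactants: 21 (2R,3S)-afzelechin; 17 benzyl bromide
Product: 22 (2R,3S)-5,7-bis(benzyloxy)-2-[4-(benzyloxy)phenyl]chroman-3-ol
Conditions: BnBr (3.3 equiv), K2CO3 (4 equiv), DMF, 0 → 23 °C
Reagents that add atoms: benzyl bromide, BrCc1ccccc1
Why: Williamson etherification with K2CO3 should alkylate the three phenols only, since the secondary 3-OH is not deprotonated.

Step 12
Reactants: 22 (2R,3S)-5,7-bis(benzyloxy)-2-[4-(benzyloxy)phenyl]chroman-3-ol; 23 N-bromosuccinimide
Product: 24 (2R,3S)-5,7-bis(benzyloxy)-2-[4-(benzyloxy)phenyl]-8-bromochroman-3-ol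
Conditions: NBS (1.0 equiv), CH2Cl2, −78 → 0 °C
Reagents that add atoms: N-bromosuccinimide, BrN1C(=O)CCC1=O
Why: Electrophilic aromatic bromination of the 5,7-dialkoxy ring A should go to C8, the less hindered of its two free positions (C6 lies between two benzyloxy groups), so that bromine blocks C8 and leaves C6 as the only nucleophilic site.

Step 13
Reactants: 20 (2R,3S)-3,7-bis(benzyloxy)-2-[4-(benzyloxy)phenyl]-4-(2-ethoxyethoxy)chromane; 24 (2R,3S)-5,7-bis(benzyloxy)-2-[4-(benzyloxy)phenyl]-8-bromochroman-3-ol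
Product: 25 (2R,3S,4S)-3,7-bis(benzyloxy)-2-[4-(benzyloxy)phenyl]-4-[(2R,3S)-5,7-bis(benzyloxy)-2-[4-(benzyloxy)phenyl]-8-bromo-3-hydroxychroman-6-yl]chromane
Conditions: 24 (3 equiv), TMSOTf (0.5 equiv), 4 Å molecular sieves, CH2Cl2, −78 → −40 °C; Et3N quench
Reagents that add atoms: none
Why: Friedel–Crafts alkylation: TMSOTf ionises the C4 ether of 20 to the benzylic cation stabilised by O1 and the 7-benzyloxy group, and ring A of 24, blocked at C8 by bromine, attacks through C6; the new stereocenter C4 is set by substrate control, the arene approaching the half-chair cation on the face opposite the adjacent C3 benzyloxy group to give the 3,4-trans (4S) product.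

Step 14
Reactants: 25 (2R,3S,4S)-3,7-bis(benzyloxy)-2-[4-(benzyloxy)phenyl]-4-[(2R,3S)-5,7-bis(benzyloxy)-2-[4-(benzyloxy)phenyl]-8-bromo-3-hydroxychroman-6-yl]chromane
Product: 26 (2R,3S,4S)-2-(4-hydroxyphenyl)-4-[(2R,3S)-3,5,7-trihydroxy-2-(4-hydroxyphenyl)chroman-6-yl]chromane-3,7-diol (CNP0325116.1)
Conditions: H2 (1 atm), Pd(OH)2/C, Et3N (1.5 equiv), THF/MeOH/H2O, 23 °C
Reagents that add atoms: none
Why: Hydrogenolysis over Pd(OH)2/C should cleave the six benzyl ethers and the aryl C–Br bond in one operation while Et3N takes up the HBr, so that no acid reaches the interflavan bond; no stereocenter is touched.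

**Compound list**

1 | (S)-2-hydroxy-3-(4-hydroxyphenyl)propanoic acid | Oc1ccc(C[C@H](O)C(=O)O)cc1 | starting material
2 | allyl bromide | C=CCBr | starting material
3 | allyl (S)-3-[4-(allyloxy)phenyl]-2-hydroxypropanoate | C=CCOc1ccc(C[C@H](O)C(=O)OCC=C)cc1 | intermediate
4 | benzyl 2,2,2-trichloroacetimidate | N=C(OCc1ccccc1)C(Cl)(Cl)Cl | starting material
5 | allyl (S)-3-[4-(allyloxy)phenyl]-2-(benzyloxy)propanoate | C=CCOc1ccc(C[C@H](OCc2ccccc2)C(=O)OCC=C)cc1 | intermediate
6 | N,O-dimethylhydroxylamine hydrochloride | CNOC.Cl | starting material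
7 | (S)-3-[4-(allyloxy)phenyl]-2-(benzyloxy)-N-methoxy-N-methylpropanamide | C=CCOc1ccc(C[C@H](OCc2ccccc2)C(=O)N(C)OC)cc1 | intermediate
8 | 4-(benzyloxy)phenylmagnesium bromide | Br[Mg]c1ccc(OCc2ccccc2)cc1 | starting material
9 | (S)-3-[4-(allyloxy)phenyl]-2-(benzyloxy)-1-[4-(benzyloxy)phenyl]propan-1-one | C=CCOc1ccc(C[C@H](OCc2ccccc2)C(=O)c2ccc(OCc3ccccc3)cc2)cc1 | intermediate
10 | (1R,2S)-3-[4-(allyloxy)phenyl]-2-(benzyloxy)-1-[4-(benzyloxy)phenyl]propan-1-ol | C=CCOc1ccc(C[C@H](OCc2ccccc2)[C@H](O)c2ccc(OCc3ccccc3)cc2)cc1 | intermediate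
11 | 4-[(2S,3R)-2-(benzyloxy)-3-[4-(benzyloxy)phenyl]-3-hydroxypropyl]phenol | Oc1ccc(C[C@H](OCc2ccccc2)[C@H](O)c2ccc(OCc3ccccc3)cc2)cc1 | intermediate
12 | potassium peroxymonosulfate, KHSO5 (used as the triple salt 2KHSO5·KHSO4·K2SO4) | [K+].[O-]S(=O)(=O)OO | starting material
13 | 4-[(2S,3R)-2-(benzyloxy)-3-[4-(benzyloxy)phenyl]-3-hydroxypropyl]-4-hydroperoxycyclohexa-2,5-dien-1-one | O=C1C=CC(OO)(C[C@H](OCc2ccccc2)[C@H](O)c2ccc(OCc3ccccc3)cc2)C=C1 | intermediate (not isolated)
14 | 4-[(2S,3R)-2-(benzyloxy)-3-[4-(benzyloxy)phenyl]-3-hydroxypropyl]-4-hydroxycyclohexa-2,5-dien-1-one | O=C1C=CC(O)(C[C@H](OCc2ccccc2)[C@H](O)c2ccc(OCc3ccccc3)cc2)C=C1 | intermediate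
15 | (2R,3S)-3-(benzyloxy)-2-[4-(benzyloxy)phenyl]-4a-hydroxy-2,3,4,4a,8,8a-hexahydro-7H-chromen-7-one (cis ring fusion; O1 on C8a, tertiary OH on C4a, C5=C6 enone, C7 ketone; either ring-fusion diastereomer, left open in the SMILES) | O=C1C=CC2(O)C[C@H](OCc3ccccc3)[C@@H](c3ccc(OCc4ccccc4)cc3)OC2C1 | intermediate (not isolated)
16 | (2R,3S)-3-(benzyloxy)-2-[4-(benzyloxy)phenyl]chroman-7-ol | Oc1ccc2C[C@H](OCc3ccccc3)[C@@H](c3ccc(OCc4ccccc4)cc3)Oc2c1 | intermediate
17 | benzyl bromide | BrCc1ccccc1 | starting material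
18 | (2R,3S)-3,7-bis(benzyloxy)-2-[4-(benzyloxy)phenyl]chromane | C(Oc1ccc2C[C@H](OCc3ccccc3)[C@@H](c3ccc(OCc4ccccc4)cc3)Oc2c1)c1ccccc1 | intermediate
19 | 2-ethoxyethanol | CCOCCO | starting material
20 | (2R,3S)-3,7-bis(benzyloxy)-2-[4-(benzyloxy)phenyl]-4-(2-ethoxyethoxy)chromane (C4 epimers, C4 left open in the SMILES) | CCOCCOC1[C@H](OCc2ccccc2)[C@@H](c2ccc(OCc3ccccc3)cc2)Oc2cc(OCc3ccccc3)ccc12 | intermediate
21 | (2R,3S)-afzelechin, (2R,3S)-2-(4-hydroxyphenyl)chromane-3,5,7-triol | Oc1cc(O)c2C[C@H](O)[C@@H](c3ccc(O)cc3)Oc2c1 | starting material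
22 | (2R,3S)-5,7-bis(benzyloxy)-2-[4-(benzyloxy)phenyl]chroman-3-ol | C(Oc1cc(OCc2ccccc2)c2C[C@H](O)[C@@H](c3ccc(OCc4ccccc4)cc3)Oc2c1)c1ccccc1 | intermediate
23 | N-bromosuccinimide | BrN1C(=O)CCC1=O | starting material
24 | (2R,3S)-5,7-bis(benzyloxy)-2-[4-(benzyloxy)phenyl]-8-bromochroman-3-ol | C(Oc1cc(OCc2ccccc2)c2C[C@H](O)[C@@H](c3ccc(OCc4ccccc4)cc3)Oc2c1Br)c1ccccc1 | intermediate
25 | (2R,3S,4S)-3,7-bis(benzyloxy)-2-[4-(benzyloxy)phenyl]-4-[(2R,3S)-5,7-bis(benzyloxy)-2-[4-(benzyloxy)phenyl]-8-bromo-3-hydroxychroman-6-yl]chromane | c1ccccc1COc1ccc(cc1)[C@H]1Oc2cc(OCc3ccccc3)ccc2[C@@H](c2c(OCc3ccccc3)c(Br)c3c(c2OCc2ccccc2)C[C@H](O)[C@@H](c2ccc(OCc4ccccc4)cc2)O3)[C@@H]1OCc1ccccc1 | intermediate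
26 | (2R,3S,4S)-2-(4-hydroxyphenyl)-4-[(2R,3S)-3,5,7-trihydroxy-2-(4-hydroxyphenyl)chroman-6-yl]chromane-3,7-diol | Oc1ccc([C@H]2Oc3cc(O)ccc3[C@@H](c3c(O)cc4c(c3O)C[C@H](O)[C@@H](c3ccc(O)cc3)O4)[C@@H]2O)cc1 | target

**Count and risks**

Total steps: 14. Longest linear sequence: 12 steps (steps 1–10, 13, 14); steps 11–12 form the second branch.

Step 8 may fail through slow loss of water from adduct 15, through acid-induced ionisation of the benzylic C2–O bond (erosion of configuration at C2), or through dienone–phenol rearrangement of 14. The fallback gives up the dearomatisation and closes the same O1–C8a bond by copper-catalysed Ullmann etherification of an aryl bromide. It sets out from Grignard reagent 8, which it shares with the main route, together with two further bought materials, and comes back at 18. Bought 4-(benzyloxy)-2-bromo-1-iodobenzene is turned into its arylmagnesium species by iodine–magnesium exchange (i-PrMgCl·LiCl, THF, −40 °C). This opens bought methyl (S)-glycidate at its CH2 carbon under CuI catalysis to give methyl (S)-3-[4-(benzyloxy)-2-bromophenyl]-2-hydroxypropanoate F1. Benzylation with imidate 4 and TfOH as in step 2 gives methyl (S)-2-(benzyloxy)-3-[4-(benzyloxy)-2-bromophenyl]propanoate F2. MeNHOMe·HCl with i-PrMgCl as in step 3 gives (S)-2-(benzyloxy)-3-[4-(benzyloxy)-2-bromophenyl]-N-methoxy-N-methylpropanamide F3, and 8 as in step 4 gives (S)-2-(benzyloxy)-3-[4-(benzyloxy)-2-bromophenyl]-1-[4-(benzyloxy)phenyl]propan-1-one F4. Zn(BH4)2 as in step 5 should give the anti alcohol (1R,2S)-2-(benzyloxy)-3-[4-(benzyloxy)-2-bromophenyl]-1-[4-(benzyloxy)phenyl]propan-1-ol F5. CuI, 1,10-phenanthroline and Cs2CO3 in toluene at 110 °C then join the carbinol oxygen to the bromine-bearing ring carbon with both stereocenters untouched, which gives 18 directly because the 7-oxygen is already benzylated.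

Step 13 may fail through poor facial selectivity at C4 (3,4-cis product) or through self-alkylation of 20. The fallback moves to anchimeric control by a 3-O-acetyl group; it sets out from 16 and comes back at 26. Hydrogenolysis of 16 (H2, Pd(OH)2/C, THF/MeOH) gives (2R,3S)-2-(4-hydroxyphenyl)chromane-3,7-diol F6. Its two phenols alone are benzylated (BnBr, K2CO3, DMF) to (2R,3S)-7-(benzyloxy)-2-[4-(benzyloxy)phenyl]chroman-3-ol F7. DDQ with 2-ethoxyethanol 19 gives (2R,3S)-7-(benzyloxy)-2-[4-(benzyloxy)phenyl]-4-(2-ethoxyethoxy)chroman-3-ol F8, and Ac2O in pyridine gives (2R,3S)-7-(benzyloxy)-2-[4-(benzyloxy)phenyl]-4-(2-ethoxyethoxy)chroman-3-yl acetate F9. With TMSOTf the acetate closes onto the C4 cation from the face of the C3 oxygen (cis-fused dioxolanylium ion), so 24 must enter at C6 from the opposite face. This should give the 3,4-trans dimer (2R,3S,4S)-7-(benzyloxy)-2-[4-(benzyloxy)phenyl]-4-[(2R,3S)-5,7-bis(benzyloxy)-2-[4-(benzyloxy)phenyl]-8-bromo-3-hydroxychroman-6-yl]chroman-3-yl acetate F10. K2CO3 in MeOH/THF removes the acetate to give (2R,3S,4S)-7-(benzyloxy)-2-[4-(benzyloxy)phenyl]-4-[(2R,3S)-5,7-bis(benzyloxy)-2-[4-(benzyloxy)phenyl]-8-bromo-3-hydroxychroman-6-yl]chroman-3-ol F11, and hydrogenolysis under the conditions of step 14 gives 26.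

Step 10 may fail through hydride abstraction at C2–H in place of C4–H or through over-oxidation to the C4 ketone. The fallback oxidises before the phenol is capped, so that the only cation within reach is the ring A para-quinone methide; it sets out from 16 and comes back at 20. DDQ (1.0 equiv) and 2-ethoxyethanol 19 in CH2Cl2 at −20 °C should convert the free 7-OH phenol into the quinone methide (C7=O, C4a=C4), which can only form at C4 and adds the alcohol there to give (2R,3S)-3-(benzyloxy)-2-[4-(benzyloxy)phenyl]-4-(2-ethoxyethoxy)chroman-7-ol F12. Benzylation as in step 9 gives 20.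

**Further compounds**

F1 | step 8 | methyl (S)-3-[4-(benzyloxy)-2-bromophenyl]-2-hydroxypropanoate | COC(=O)[C@@H](O)Cc1ccc(OCc2ccccc2)cc1Br
F2 | step 8 | methyl (S)-2-(benzyloxy)-3-[4-(benzyloxy)-2-bromophenyl]propanoate | COC(=O)[C@@H](OCc1ccccc1)Cc1ccc(OCc2ccccc2)cc1Br
F3 | step 8 | (S)-2-(benzyloxy)-3-[4-(benzyloxy)-2-bromophenyl]-N-methoxy-N-methylpropanamide | CON(C)C(=O)[C@@H](OCc1ccccc1)Cc1ccc(OCc2ccccc2)cc1Br
F4 | step 8 | (S)-2-(benzyloxy)-3-[4-(benzyloxy)-2-bromophenyl]-1-[4-(benzyloxy)phenyl]propan-1-one | O=C([C@@H](OCc1ccccc1)Cc1ccc(OCc2ccccc2)cc1Br)c1ccc(OCc2ccccc2)cc1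
F5 | step 8 | (1R,2S)-2-(benzyloxy)-3-[4-(benzyloxy)-2-bromophenyl]-1-[4-(benzyloxy)phenyl]propan-1-ol | O[C@@H]([C@@H](OCc1ccccc1)Cc1ccc(OCc2ccccc2)cc1Br)c1ccc(OCc2ccccc2)cc1
F6 | step 13 | (2R,3S)-2-(4-hydroxyphenyl)chromane-3,7-diol | Oc1ccc2C[C@H](O)[C@@H](c3ccc(O)cc3)Oc2c1
F7 | step 13 | (2R,3S)-7-(benzyloxy)-2-[4-(benzyloxy)phenyl]chroman-3-ol | C(Oc1ccc2C[C@H](O)[C@@H](c3ccc(OCc4ccccc4)cc3)Oc2c1)c1ccccc1
F8 | step 13 | (2R,3S)-7-(benzyloxy)-2-[4-(benzyloxy)phenyl]-4-(2-ethoxyethoxy)chroman-3-ol (C4 epimers) | CCOCCOC1[C@H](O)[C@@H](c2ccc(OCc3ccccc3)cc2)Oc2cc(OCc3ccccc3)ccc12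
F9 | step 13 | (2R,3S)-7-(benzyloxy)-2-[4-(benzyloxy)phenyl]-4-(2-ethoxyethoxy)chroman-3-yl acetate (C4 epimers) | CCOCCOC1[C@H](OC(C)=O)[C@@H](c2ccc(OCc3ccccc3)cc2)Oc2cc(OCc3ccccc3)ccc12
F10 | step 13 | (2R,3S,4S)-7-(benzyloxy)-2-[4-(benzyloxy)phenyl]-4-[(2R,3S)-5,7-bis(benzyloxy)-2-[4-(benzyloxy)phenyl]-8-bromo-3-hydroxychroman-6-yl]chroman-3-yl acetate | c1ccccc1COc1ccc(cc1)[C@H]1Oc2cc(OCc3ccccc3)ccc2[C@@H](c2c(OCc3ccccc3)c(Br)c3c(c2OCc2ccccc2)C[C@H](O)[C@@H](c2ccc(OCc4ccccc4)cc2)O3)[C@@H]1OC(C)=O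
F11 | step 13 | (2R,3S,4S)-7-(benzyloxy)-2-[4-(benzyloxy)phenyl]-4-[(2R,3S)-5,7-bis(benzyloxy)-2-[4-(benzyloxy)phenyl]-8-bromo-3-hydroxychroman-6-yl]chroman-3-ol | c1ccccc1COc1ccc(cc1)[C@H]1Oc2cc(OCc3ccccc3)ccc2[C@@H](c2c(OCc3ccccc3)c(Br)c3c(c2OCc2ccccc2)C[C@H](O)[C@@H](c2ccc(OCc4ccccc4)cc2)O3)[C@@H]1O
F12 | step 10 | (2R,3S)-3-(benzyloxy)-2-[4-(benzyloxy)phenyl]-4-(2-ethoxyethoxy)chroman-7-ol (C4 epimers) | CCOCCOC1[C@H](OCc2ccccc2)[C@@H](c2ccc(OCc3ccccc3)cc2)Oc2cc(O)ccc12
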